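**Plan**
- Retrosynthesis: the silyl and methoxymethyl groups are removed and the methylene C13' is restored to a 1,3-dithiane carbon. The chain is then cut at C13'–C14' and C12'–C13' in one operation, giving (S)-1,2-epoxybutane, a 2-silyl-1,3-dithiane and an aryl-tethered C12 iodide. The iodide is cut at ring C5–C1' into an aryl Grignard reagent and 1,12-dibromododecane.
- Forward: the protected resorcinol ring is joined to the C12 chain by a copper-catalysed Grignard coupling, and the bromide is exchanged for iodide. The silyl dithiane is then united in one flask first with the epoxide and then with the iodide. No ring is formed anywhere. Desulfurisation and acid deprotection finish the synthesis.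
- Enabling feature: in the chain C1'–C17' on ring carbon C5 of the benzene-1,3-diol ring, C13' is a plain CH2 between C12' and C14' and lies two bonds from the carbinol C15'. It can therefore be a dithiane carbon that reacts twice as a nucleophile, and the oxygen on C15' is placed to take over silicon from C13'.
- Stereochemistry: the only stereocentre, C15' (S), is bought with (S)-1,2-epoxybutane. The epoxide is opened at its CH2 group, so the C–O bond at the stereocentre is never broken.

Key step: step 5

Remark: the side chain is numbered C1' (benzylic, on ring carbon C5) to C17' (methyl), the target SMILES corresponds to the 15'S carbinol, and dodec-11-yn-1-ol (used only in a fallback) is assumed to be purchasable.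

**Route**

Step 1
Reactants: 1 5-bromoresorcinol
Product: 2 1-bromo-3,5-bis(methoxymethoxy)benzene
Conditions: NaH (2.4 equiv), MOMCl (2.4 equiv), DMF, 0 °C → rt
Reagents that add atoms: chloromethyl methyl ether (MOMCl), COCCl
Why: Williamson-type O-alkylation of the doubly deprotonated resorcinol with the reactive α-chloro ether should give the bis(methoxymethyl) acetal, a protecting group that is inert to the Grignard, organolithium and nickel steps and falls off in the final acid treatment.

Step 2
Reactants: 2 1-bromo-3,5-bis(methoxymethoxy)benzene, 3 1,12-dibromododecane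
Product: 5 1-(12-bromododecyl)-3,5-bis(methoxymethoxy)benzene, via aryl Grignard reagent 4 (not isolated)
Conditions: Mg, I2 (cat.), THF, reflux; then 3 (3 equiv), Li2CuCl4 (3 mol %), THF, −10 °C → rt
Reagents that add atoms: none
Why: Kochi-type copper-catalysed cross-coupling of an aryl Grignard reagent with a primary alkyl bromide (Li2CuCl4) forms the ring C5–C1' bond, and the threefold excess of the symmetrical dibromide should keep the second bromide end intact by statistics while the surplus is recovered on chromatography.

Step 3
Reactants: 5 1-(12-bromododecyl)-3,5-bis(methoxymethoxy)benzene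
Product: 6 1-(12-iodododecyl)-3,5-bis(methoxymethoxy)benzene
Conditions: NaI (3 equiv), acetone, reflux
Reagents that add atoms: sodium iodide (NaI), [Na+].[I-]
Why: Finkelstein halide exchange, driven by precipitation of NaBr from acetone, should convert the primary bromide into the more reactive iodide needed for fast SN2 alkylation of a hindered carbanion.

Step 4
Reactants: 7 1,3-dithiane
Product: 9 tert-butyl(1,3-dithian-2-yl)dimethylsilane, via 2-lithio-1,3-dithiane 8 (not isolated)
Conditions: n-BuLi, THF, −30 °C; TBSCl, −78 °C → rt
Reagents that add atoms: tert-butyldimethylsilyl chloride (TBSCl), CC(C)(C)[Si](C)(C)Cl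
Why: Corey–Seebach metalation of 1,3-dithiane at C2 followed by trapping of the sulfur-stabilised carbanion with the silyl chloride is a standard C-silylation and places the migrating group on the future C13'.

Step 5
Reactants: 9 tert-butyl(1,3-dithian-2-yl)dimethylsilane, 10 (S)-1,2-epoxybutane, 6 1-(12-iodododecyl)-3,5-bis(methoxymethoxy)benzene
Product: 14 2-{12-[3,5-bis(methoxymethoxy)phenyl]dodecyl}-2-[(2S)-2-(tert-butyldimethylsilyloxy)butyl]-1,3-dithiane, via lithiated silyl dithiane 11 (not isolated), via lithium alkoxide 12 (not isolated), via Brook-rearranged dithianyllithium 13 (not isolated)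
Conditions: 9 (1.35 equiv), t-BuLi (1.3 equiv), Et2O, −78 → −45 °C; 10 (1.3 equiv), Et2O, −78 → −25 °C; then 6 (1.0 equiv), HMPA (4 equiv), THF, −78 °C → rt
Reagents that add atoms: none
Why: t-BuLi removes the remaining C2 proton of 9 to give 11, which in ether opens epoxide 10 by SN2 attack at the unsubstituted CH2 group (bond C13'–C14') to give alkoxide 12, stable in this weakly coordinating solvent; on addition of HMPA the lithium ion is solvated, the alkoxide attacks silicon through a five-membered siliconate and the silyl group moves from C13' to the oxygen on C15' (1,4-Brook rearrangement), producing dithianyllithium 13, which is alkylated by the primary iodide 6 (bond C12'–C13'). The closest known reaction type is the solvent-controlled three-component linchpin coupling of 2-silyl-1,3-dithianes (anion relay through a Brook rearrangement), ended here by a classical Corey–Seebach alkylation. No ring is closed and no stereocentre is created: C15' is carried over from 10 with its C–O bond untouched, so it remains S. The step needs regioselective epoxide opening, secured by the bulk of the silylated anion and the monosubstituted epoxide; correct timing of the silyl shift, secured by keeping HMPA out until 10 is consumed; and chemoselectivity for SN2 at the iodide, secured by using t-BuLi in slight deficit to 9 so that no free alkyllithium remains to metalate the arene between its two acetal oxygens or to exchange with the iodide. The migrated silyl group also protects the carbinol for the nickel step that follows.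

Step 6
Reactants: 14 2-{12-[3,5-bis(methoxymethoxy)phenyl]dodecyl}-2-[(2S)-2-(tert-butyldimethylsilyloxy)butyl]-1,3-dithiane
Product: 15 tert-butyl({(3S)-17-[3,5-bis(methoxymethoxy)phenyl]heptadecan-3-yl}oxy)dimethylsilane
Conditions: Raney Ni (W-2, excess), EtOH, reflux
Reagents that add atoms: none
Why: Mozingo-type reductive desulfurisation, in which hydrogen-rich Raney Ni cleaves the four C–S bonds of the thioketal and replaces them by C–H to leave the methylene C13', should spare the silyl ether, the acetals and the arene, while the silyl group keeps C15' safe from nickel-mediated dehydrogenation.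

Step 7
Reactants: 15 tert-butyl({(3S)-17-[3,5-bis(methoxymethoxy)phenyl]heptadecan-3-yl}oxy)dimethylsilane
Product: 16 hansfordiol C, 5-[(15S)-15-hydroxyheptadecyl]benzene-1,3-diol
Conditions: HCl (1.25 M in MeOH), rt → 40 °C
Reagents that add atoms: none
Why: Acid-catalysed methanolysis should cleave both aryl methoxymethyl acetals (the formaldehyde unit being trapped as dimethoxymethane so that it cannot alkylate the electron-rich ring) and the secondary silyl ether without breaking the C15'–O bond, so the S configuration is retained.

**Compound list**
1 | 5-bromoresorcinol (5-bromobenzene-1,3-diol) | Oc1cc(O)cc(Br)c1 | starting material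
2 | 1-bromo-3,5-bis(methoxymethoxy)benzene | COCOc1cc(Br)cc(OCOC)c1 | intermediate
3 | 1,12-dibromododecane | BrCCCCCCCCCCCCBr | starting material
4 | [3,5-bis(methoxymethoxy)phenyl]magnesium bromide | COCOc1cc([Mg]Br)cc(OCOC)c1 | intermediate
5 | 1-(12-bromododecyl)-3,5-bis(methoxymethoxy)benzene | BrCCCCCCCCCCCCc1cc(OCOC)cc(OCOC)c1 | intermediate
6 | 1-(12-iodododecyl)-3,5-bis(methoxymethoxy)benzene | ICCCCCCCCCCCCc1cc(OCOC)cc(OCOC)c1 | intermediate
7 | 1,3-dithiane | C1CSCSC1 | starting material
8 | 2-lithio-1,3-dithiane | [Li]C1SCCCS1 | intermediate
9 | tert-butyl(1,3-dithian-2-yl)dimethylsilane | CC(C)(C)[Si](C)(C)C1SCCCS1 | intermediate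
10 | (S)-1,2-epoxybutane, (2S)-2-ethyloxirane | CC[C@H]1CO1 | starting material
11 | tert-butyl(2-lithio-1,3-dithian-2-yl)dimethylsilane | [Li]C1(SCCCS1)[Si](C)(C)C(C)(C)C | intermediate
12 | lithium (2S)-1-[2-(tert-butyldimethylsilyl)-1,3-dithian-2-yl]butan-2-olate | CC[C@H](O[Li])CC1(SCCCS1)[Si](C)(C)C(C)(C)C | intermediate
13 | 2-[(2S)-2-(tert-butyldimethylsilyloxy)butyl]-2-lithio-1,3-dithiane | CC[C@H](O[Si](C)(C)C(C)(C)C)CC1([Li])SCCCS1 | intermediate
14 | 2-{12-[3,5-bis(methoxymethoxy)phenyl]dodecyl}-2-[(2S)-2-(tert-butyldimethylsilyloxy)butyl]-1,3-dithiane | CC[C@H](O[Si](C)(C)C(C)(C)C)CC1(SCCCS1)CCCCCCCCCCCCc1cc(OCOC)cc(OCOC)c1 | intermediate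
15 | tert-butyl({(3S)-17-[3,5-bis(methoxymethoxy)phenyl]heptadecan-3-yl}oxy)dimethylsilane | CC[C@H](O[Si](C)(C)C(C)(C)C)CCCCCCCCCCCCCCc1cc(OCOC)cc(OCOC)c1 | intermediate
16 | hansfordiol C, 5-[(15S)-15-hydroxyheptadecyl]benzene-1,3-diol | CC[C@H](O)CCCCCCCCCCCCCCc1cc(O)cc(O)c1 | target

**Summary**
Total step count: 7. Longest linear sequence: 6 steps (steps 1, 2, 3, 5, 6, 7); the dithiane arm (step 4) joins at step 5.

**Steps most likely to fail**

1. Step 5. The silyl group may migrate before the epoxide is consumed, so that the relayed anion takes up a second epoxide. The SN2 alkylation of the hindered tertiary carbanion may also be slow, so that E2 loss of HI from the iodide or proton transfer takes over. Fallback: the same two bonds are made in separate operations, setting out from 1,3-dithiane 7. Metalation (n-BuLi, THF, −30 °C) gives 8, which opens epoxide 10 at its CH2 group; a water quench should give (2S)-1-(1,3-dithian-2-yl)butan-2-ol F1. Silylation (TBSCl, imidazole, DMF) gives tert-butyl{[(2S)-1-(1,3-dithian-2-yl)butan-2-yl]oxy}dimethylsilane F2. Deprotonation of F2 with one equivalent of t-BuLi in THF/HMPA at −78 °C produces the same carbanion 13 by a plain acid–base step, before any arene is present. Alkylation with iodide 6 then comes back to the route at 14.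

2. Step 2. The dibromide may be arylated at both ends, the Grignard reagent may homocouple, or magnesium insertion into the electron-rich aryl bromide may be sluggish. Fallback: the ring–chain bond is made by Sonogashira coupling, setting out from 2. Coupling with dodec-11-yn-1-ol (Pd(PPh3)2Cl2, CuI, Et3N, 80 °C) should give 12-[3,5-bis(methoxymethoxy)phenyl]dodec-11-yn-1-ol F3. Hydrogenation (H2, Pd/C, EtOAc) gives 12-[3,5-bis(methoxymethoxy)phenyl]dodecan-1-ol F4. Appel-type iodination (I2, PPh3, imidazole, CH2Cl2, 0 °C) comes back to the route at 6 and makes step 3 unnecessary.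

3. Step 6. Hydrogenolysis of the hindered thioketal may be incomplete, alkenes may form by partial elimination on the nickel surface, and the activity of the nickel varies from batch to batch. Fallback: the sulfur is removed by hydrolysis and the resulting carbonyl group by deoxygenation, setting out from 14. Alkylative hydrolysis (MeI, CaCO3, MeCN/H2O, 45 °C) should give (3S)-17-[3,5-bis(methoxymethoxy)phenyl]-3-[(tert-butyldimethylsilyl)oxy]heptadecan-5-one F5. Condensation with tosylhydrazide (EtOH, rt) gives the tosylhydrazone N'-{(3S)-17-[3,5-bis(methoxymethoxy)phenyl]-3-[(tert-butyldimethylsilyl)oxy]heptadecan-5-ylidene}-4-methylbenzenesulfonohydrazide F6. Reduction with catecholborane (CHCl3, 0 °C) followed by NaOAc·3H2O at reflux releases sulfinate and N2 and comes back to the route at 15.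

**Further compounds**
F1 | step 5 | (2S)-1-(1,3-dithian-2-yl)butan-2-ol | CC[C@H](O)CC1SCCCS1
F2 | step 5 | tert-butyl{[(2S)-1-(1,3-dithian-2-yl)butan-2-yl]oxy}dimethylsilane | CC[C@H](O[Si](C)(C)C(C)(C)C)CC1SCCCS1
F3 | step 2 | 12-[3,5-bis(methoxymethoxy)phenyl]dodec-11-yn-1-ol | OCCCCCCCCCCC#Cc1cc(OCOC)cc(OCOC)c1
F4 | step 2 | 12-[3,5-bis(methoxymethoxy)phenyl]dodecan-1-ol | OCCCCCCCCCCCCc1cc(OCOC)cc(OCOC)c1
F5 | step 6 | (3S)-17-[3,5-bis(methoxymethoxy)phenyl]-3-[(tert-butyldimethylsilyl)oxy]heptadecan-5-one | CC[C@H](O[Si](C)(C)C(C)(C)C)CC(=O)CCCCCCCCCCCCc1cc(OCOC)cc(OCOC)c1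
F6 | step 6 | N'-{(3S)-17-[3,5-bis(methoxymethoxy)phenyl]-3-[(tert-butyldimethylsilyl)oxy]heptadecan-5-ylidene}-4-methylbenzenesulfonohydrazide | CC[C@H](O[Si](C)(C)C(C)(C)C)CC(=NNS(=O)(=O)c1ccc(C)cc1)CCCCCCCCCCCCc2cc(OCOC)cc(OCOC)c2
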